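The quinone ring is built by a thermal cyclobutenone ring expansion. The disconnection is the ring bond between C-3, which carries the docosyl chain, and the C-4 carbonyl next to C-5(OMe). A 4-alkenyl-2-methoxycyclobutenone, made from dimethyl squarate and an α-lithiated enol ether of tetracosanal, opens on heating to a dienylketene. 6π-Electrocyclisation joins the ketene carbon (C-4) to the alkene terminus (C-3), and aromatisation gives a phenol that already carries the chain and all four ring oxygens; oxidation then delivers the quinone. The step exploits the alternating oxygenation of the benzoquinone ring: C-1, C-4, C-5 and C-6 come from the squarate ring, C-2(O) and C-3(docosyl) from the enol ether.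

Key step: step 5

Remark: the target is achiral; the tetracos-1-enyl compounds are handled as E/Z mixtures and the cyclobutenones as racemates, because both elements are erased in step 5, so their SMILES carry no descriptors at these positions.

Step 1
Reactants: 1 tetracosan-1-ol
Product: 2 tetracosanal
Conditions: IBX, EtOAc, 80 °C
Reagents that add atoms: none
Why: IBX oxidation of a primary alcohol stops at the aldehyde, and hot ethyl acetate dissolves the long-chain substrate while the iodine reagent and its reduced form are removed by filtration (hypervalent iodine alcohol oxidation).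

Step 2
Reactants: 2 tetracosanal
Product: 4 1-(methoxymethoxy)tetracos-1-ene (E/Z mixture), via potassium enolate 3 (not isolated)
Conditions: KH, THF, 0 °C to rt; then MOMCl, −78 to 0 °C
Reagents that add atoms: chloromethyl methyl ether, COCCl
Why: Irreversible deprotonation by KH gives the potassium enolate, whose oxygen should be alkylated by the hard, oxocarbenium-like chloromethyl ether (enolate O-alkylation), and the geometric mixture needs no separation.

Step 3
Reactants: 4 1-(methoxymethoxy)tetracos-1-ene; 5 dimethyl squarate (3,4-dimethoxycyclobut-3-ene-1,2-dione)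
Product: 8 2,3,4-trimethoxy-4-[1-(methoxymethoxy)tetracos-1-en-1-yl]cyclobut-2-en-1-one (racemic), via alkenyllithium 6 (not isolated), via lithium alkoxide 7 (not isolated)
Conditions: sec-BuLi, THF, −78 to −40 °C; then 5, THF, −78 °C; then MeOTf, −78 to 0 °C
Reagents that add atoms: methyl trifluoromethanesulfonate, COS(=O)(=O)C(F)(F)F
Why: The methoxymethoxy group directs vinylic α-lithiation by chelation (directed α-metalation of an alkoxymethyl vinyl ether), the alkenyllithium adds 1,2 to one of the two equivalent carbonyl groups of the squarate, and O-methylation of the tertiary alkoxide blocks that oxygen against later ionisation, the quaternary centre forming as a racemate.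

Step 4
Reactants: 8 2,3,4-trimethoxy-4-[1-(methoxymethoxy)tetracos-1-en-1-yl]cyclobut-2-en-1-one
Product: 11 2,4-dimethoxy-4-[1-(methoxymethoxy)tetracos-1-en-1-yl]cyclobut-2-en-1-one (racemic), via aluminium alkoxide 9 (not isolated), via allylic trifluoroacetate 10 (not isolated)
Conditions: i-Bu2AlH, CH2Cl2, −78 °C; then 2,6-lutidine, (CF3CO)2O, −78 to 0 °C; then aq. NaHCO3
Reagents that add atoms: water, O
Why: 1,2-Reduction of the vinylogous ester carbonyl and ionisation of the allylic trifluoroacetate give a methoxy-stabilised cyclobutenyl cation that water captures at C-3, so loss of methanol moves the carbonyl to the former C-3 (Stork–Danheiser type 1,3-carbonyl transposition), while only the secondary oxygen can be acylated and the lutidine buffer spares the enol ether.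

Step 5
Reactants: 11 2,4-dimethoxy-4-[1-(methoxymethoxy)tetracos-1-en-1-yl]cyclobut-2-en-1-one
Product: 15 3-docosyl-5-methoxy-2-(methoxymethoxy)cyclohexa-2,5-diene-1,4-dione, via dienylketene 12 (not isolated), via cyclohexadienone 13 (not isolated), via phenol 14 (not isolated)
Conditions: toluene, 110 °C, Ar; then (NH4)2Ce(NO3)6, MeCN/THF/H2O, 0 °C
Reagents that add atoms: water, O
Why: Heating triggers conrotatory 4π-electrocyclic opening of the cyclobutenone C-1–C-4 bond, and the donor 4-methoxy group rotates outward so that the alkenyl group ends up cis to the ketene in dienylketene 12. Disrotatory 6π-electrocyclisation then joins the ketene carbon, which already has C–OMe as its neighbour, to the alkene terminus bearing the docosyl chain; this closes the six-membered carbocycle of cyclohexadienone 13, and enolisation to phenol 14 erases the transient sp3 centre, so no stereocentre remains. The closest known reaction type is the Moore–Liebeskind ring expansion of 4-alkenyl- and 4-aryl-cyclobutenones to hydroquinone derivatives. The regiochemistry is fixed by connectivity, because the transposition of step 4 placed C–OMe next to the ketene carbon and C–H next to the quaternary carbon, and the torquoselectivity is secured by the 4-methoxy substituent. (NH4)2Ce(NO3)6 should then oxidise the 4-methoxyphenol unit selectively, the free hydroxyl and its para methoxy group becoming the two quinone carbonyls with loss of methanol, while the methoxymethyl ether and the other methoxy group stay in place.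

Step 6
Reactants: 15 3-docosyl-5-methoxy-2-(methoxymethoxy)cyclohexa-2,5-diene-1,4-dione
Product: 16 3-docosyl-2-hydroxy-5-methoxycyclohexa-2,5-diene-1,4-dione
Conditions: 2 M HCl, THF, rt
Reagents that add atoms: none
Why: The methoxymethyl group on the quinone oxygen is a vinylogous acylal and should hydrolyse under mild aqueous acid (acetal hydrolysis), whereas the C-5 methyl vinylogous ester needs far harsher conditions.

Compound list
1 | tetracosan-1-ol | CCCCCCCCCCCCCCCCCCCCCCCCO | starting material
2 | tetracosanal | CCCCCCCCCCCCCCCCCCCCCCCC=O | intermediate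
3 | potassium tetracos-1-en-1-olate | CCCCCCCCCCCCCCCCCCCCCCC=C[O-].[K+] | intermediate
4 | 1-(methoxymethoxy)tetracos-1-ene (E/Z mixture) | CCCCCCCCCCCCCCCCCCCCCCC=COCOC | intermediate
5 | dimethyl squarate (3,4-dimethoxycyclobut-3-ene-1,2-dione) | COC1=C(OC)C(=O)C1=O | starting material
6 | [1-(methoxymethoxy)tetracos-1-en-1-yl]lithium | [Li]C(OCOC)=CCCCCCCCCCCCCCCCCCCCCCC | intermediate
7 | lithium 2,3-dimethoxy-1-[1-(methoxymethoxy)tetracos-1-en-1-yl]-4-oxocyclobut-2-en-1-olate | COC1=C(OC)C(O[Li])(C(OCOC)=CCCCCCCCCCCCCCCCCCCCCCC)C1=O | intermediate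
8 | 2,3,4-trimethoxy-4-[1-(methoxymethoxy)tetracos-1-en-1-yl]cyclobut-2-en-1-one (racemic) | COC1=C(OC)C(OC)(C(OCOC)=CCCCCCCCCCCCCCCCCCCCCCC)C1=O | intermediate
9 | diisobutylaluminium 2,3,4-trimethoxy-4-[1-(methoxymethoxy)tetracos-1-en-1-yl]cyclobut-2-en-1-olate | COC1=C(OC)C(OC)(C(OCOC)=CCCCCCCCCCCCCCCCCCCCCCC)C1O[Al](CC(C)C)CC(C)C | intermediate
10 | 2,3,4-trimethoxy-4-[1-(methoxymethoxy)tetracos-1-en-1-yl]cyclobut-2-en-1-yl trifluoroacetate | COC1=C(OC)C(OC)(C(OCOC)=CCCCCCCCCCCCCCCCCCCCCCC)C1OC(=O)C(F)(F)F | intermediate
11 | 2,4-dimethoxy-4-[1-(methoxymethoxy)tetracos-1-en-1-yl]cyclobut-2-en-1-one (racemic) | COC1=CC(OC)(C(OCOC)=CCCCCCCCCCCCCCCCCCCCCCC)C1=O | intermediate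
12 | (3E)-2,4-dimethoxy-5-(methoxymethoxy)octacosa-1,3,5-trien-1-one | O=C=C(OC)/C=C(/OC)C(OCOC)=CCCCCCCCCCCCCCCCCCCCCCC | intermediate
13 | 6-docosyl-2,4-dimethoxy-5-(methoxymethoxy)cyclohexa-2,4-dien-1-one (racemic) | COC1=CC(OC)=C(OCOC)C(CCCCCCCCCCCCCCCCCCCCCC)C1=O | intermediate
14 | 2-docosyl-4,6-dimethoxy-3-(methoxymethoxy)phenol | COc1cc(OC)c(OCOC)c(CCCCCCCCCCCCCCCCCCCCCC)c1O | intermediate
15 | 3-docosyl-5-methoxy-2-(methoxymethoxy)cyclohexa-2,5-diene-1,4-dione | COC1=CC(=O)C(OCOC)=C(CCCCCCCCCCCCCCCCCCCCCC)C1=O | intermediate
16 | 3-docosyl-2-hydroxy-5-methoxycyclohexa-2,5-diene-1,4-dione | COC1=CC(=O)C(O)=C(CCCCCCCCCCCCCCCCCCCCCC)C1=O | target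

Total step count: 6. Longest linear sequence: 6 steps (from 1; dimethyl squarate 5 enters in step 3).

Steps most likely to fail

1. Step 3. The vinylic deprotonation of 4 may stay incomplete or be diverted to the allylic position, one geometric isomer may resist metalation, and the long-chain substrate may precipitate at low temperature before it is lithiated. The fallback sets out from 2 and comes back to the route at 6; it makes the alkenyllithium by tin–lithium exchange instead of C–H deprotonation. Pinnick oxidation of 2 (NaClO2, NaH2PO4, 2-methylbut-2-ene, t-BuOH/THF/H2O) should give tetracosanoic acid F1. Esterification (MOMCl, i-Pr2NEt, CH2Cl2) should give methoxymethyl tetracosanoate F2. Enolisation in the presence of the trap (KN(SiMe3)2, (PhO)2P(O)Cl, THF/DMPU, −78 °C) should give the ketene acetal phosphate 1-(methoxymethoxy)tetracos-1-en-1-yl diphenyl phosphate F3. Stannylation (Pd(PPh3)4 as zerovalent palladium catalyst, Me3SnSnMe3, LiCl, THF, 65 °C) should give trimethyl[1-(methoxymethoxy)tetracos-1-en-1-yl]stannane F4. MeLi in THF at −78 °C then delivers 6, which is added to 5 and methylated as in step 3.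

2. Step 2. Aldol self-condensation may compete while the enolate forms beside unreacted aldehyde, and the enolate may be alkylated on carbon instead of oxygen. The fallback sets out from 2 and comes back at 4; it generates the enolate by Si–O cleavage in the absence of aldehyde. Silylation (Me3SiCl, Et3N, DMF, 80 °C) should give trimethyl(tetracos-1-en-1-yloxy)silane F5, which is purified. MeLi (THF, 0 °C) should convert it into lithium tetracos-1-en-1-olate F6, and MOMCl in THF/DMPU at −78 to 0 °C should O-alkylate this to 4.

3. Step 4. Cation generation may not stay at the secondary carbinol carbon: protonolysis of the enol ether or ionisation of the tertiary methyl ether would scramble the substitution pattern, and the aluminium alkoxide may acylate sluggishly. The fallback sets out from 8 and comes back at 11; it exchanges the C-3 methoxy group for hydrogen without any cationic intermediate. Addition–elimination of hydroxide (LiOH, THF/H2O, 0 °C) should give the vinylogous acid 3-hydroxy-2,4-dimethoxy-4-[1-(methoxymethoxy)tetracos-1-en-1-yl]cyclobut-2-en-1-one F7; its O–C–C–C–O unit is symmetric in the four-membered ring, so sulfonylation at either oxygen leads to the same racemate. PhNTf2 and Et3N in CH2Cl2 should give 2,4-dimethoxy-4-[1-(methoxymethoxy)tetracos-1-en-1-yl]-3-oxocyclobut-1-en-1-yl trifluoromethanesulfonate F8. Reduction of the enol triflate (Pd(PPh3)4 as zerovalent palladium catalyst, Bu3SnH, LiCl, THF, rt) should give 11.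

Further compounds
F1 | step 3 | tetracosanoic acid | CCCCCCCCCCCCCCCCCCCCCCCC(=O)O
F2 | step 3 | methoxymethyl tetracosanoate | CCCCCCCCCCCCCCCCCCCCCCCC(=O)OCOC
F3 | step 3 | 1-(methoxymethoxy)tetracos-1-en-1-yl diphenyl phosphate | CCCCCCCCCCCCCCCCCCCCCCC=C(OCOC)OP(=O)(Oc1ccccc1)Oc1ccccc1
F4 | step 3 | trimethyl[1-(methoxymethoxy)tetracos-1-en-1-yl]stannane | CCCCCCCCCCCCCCCCCCCCCCC=C(OCOC)[Sn](C)(C)C
F5 | step 2 | trimethyl(tetracos-1-en-1-yloxy)silane | CCCCCCCCCCCCCCCCCCCCCCC=CO[Si](C)(C)C
F6 | step 2 | lithium tetracos-1-en-1-olate | CCCCCCCCCCCCCCCCCCCCCCC=C[O-].[Li+]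
F7 | step 4 | 3-hydroxy-2,4-dimethoxy-4-[1-(methoxymethoxy)tetracos-1-en-1-yl]cyclobut-2-en-1-one | COC1=C(O)C(OC)(C(OCOC)=CCCCCCCCCCCCCCCCCCCCCCC)C1=O
F8 | step 4 | 2,4-dimethoxy-4-[1-(methoxymethoxy)tetracos-1-en-1-yl]-3-oxocyclobut-1-en-1-yl trifluoromethanesulfonate | COC1=C(OS(=O)(=O)C(F)(F)F)C(OC)(C(OCOC)=CCCCCCCCCCCCCCCCCCCCCCC)C1=O
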